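If a catalyst keeps a steady pace, what a flask can reach by a given time is its loading times that pace times the time, and I held that reach against the substrate charged.

| setting | violet | south-west | north | south-east | east | west | north-west |
|---|---|---|---|---|---|---|---|
| substrate | 0.055 M | 0.050 M | 0.15 M | 0.012 M | 0.025 M | 0.080 M | 0.050 M |
| partner | 3 equiv | 3.00 equiv | 0.990 equiv | 9.00 equiv | 1.50 equiv | 4.50 equiv | 3.00 equiv |
| free catalyst | 2.5 mol% | 2.5 mol% | 2.5 mol% | 0.6 mol% | 4 mol% | 10 mol% | 0.8 mol% |
| remark | run made earlier |  |  |  |  |  |  |
| time |  | 30 h | 30 h | 30 h | 30 h | 30 h | 30 h |

violet run (percent of the substrate charged)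

| time / h | product / % | substrate / % |
|---|---|---|
| 0.667 | 0.6 | 98.6 |
| 2.00 | 1.0 | 97.5 |
| 4.00 | 4.2 | 95.3 |
| 6.00 | 4.9 | 92.8 |
| 8.00 | 6.3 | 92.6 |
| 10.0 | 8.7 | 89.4 |

(readings scatter by 0.5 percentage points)

- in percentages every species weighs as the substrate in it: one spent catalyst counts as two
- candidate steps: partner -> decomposed reagent; substrate + free catalyst -> catalyst intermediate A; partner + catalyst intermediate B <-> catalyst intermediate C; catalyst intermediate C -> released group + catalyst intermediate D; catalyst intermediate D -> free catalyst + product; catalyst intermediate C + product -> spent catalyst; catalyst intermediate A -> catalyst intermediate B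
- no earlier run changes the charge of free catalyst; that part of a forecast is a guess

1. all flasks from highest to lowest amount of product, in percent of the substrate charged, at 30 h (south-west / north / south-east / east / west / north-west)
2. the amount of product, in percent of the substrate charged of the flask you put first, at 30 h
3. the amount of product, in percent of the substrate charged of the flask you put last, at 30 h

I read the violet run row by row. Product in the violet run stood at 4.9% by 6.00 h and at 8.7% by 10.0 h. Divided by the loading of 2.5 mol% and by the time, these rows gave 0.327 h⁻¹ and 0.348 h⁻¹. I took the second as the pace, the product made per catalyst charged per hour, or turnover frequency. The scatter of 0.5 percentage points covered the gap between the two, while substrate was still at 89.4%.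

Then I read the loading column against that pace for 30 h. West, with 10 mol%, had the highest loading, and its reach of 104% stood above the charge, so I expected west close to complete. East followed at 41.8%, south-west and north, with equal loadings, at 26.1%, north-west at 8.35% and south-east at 6.26%. This was partly a guess, because no earlier run changed the loading and the pace was read at 0.055 M of substrate.

The forecast gave west > south-west > north > east > north-west > south-east, with 68% (42% to 92%) for the first flask and 4.5% (2.5% to 7.5%) for the last, holding that west “should fall short of completion”. My reckoning differed from it by placing east second and by setting west higher.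

The flasks gave west > north > east > south-west > north-west > south-east, with 90.1% in west and 3.25% in south-east, which was about half of its reach.

    partner → decomposed reagent (k = 0.0140 h⁻¹)
    substrate + free catalyst → catalyst intermediate A (k = 26.0 L mol⁻¹ h⁻¹)
    partner + catalyst intermediate B ⇌ catalyst intermediate C (K = 80.0 L mol⁻¹, k = 120 L mol⁻¹ h⁻¹)
    catalyst intermediate C → released group + catalyst intermediate D (k = 4.50 h⁻¹)
    catalyst intermediate D → free catalyst + product (k = 0.780 h⁻¹)
    catalyst intermediate C + product → spent catalyst (k = 0.0280 L mol⁻¹ h⁻¹)
    catalyst intermediate A → catalyst intermediate B (k = 2.70 h⁻¹)

In west, a free catalyst took up substrate at 2.08 h⁻¹ at the start, faster than the 0.78 h⁻¹ at which catalyst intermediate D released it. By 30.0 h in west, with 7.31% of the substrate left, uptake per free catalyst had fallen to 0.152 h⁻¹, slower than that step, and free catalyst held 74.1% of the catalyst against 17.9% in catalyst intermediate D.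

For west read at 12 h, the same pace gave a reach of 41.8%. The computed west flask at that time stood at 43.5%, with 49.7% of its substrate left.

(All runs are simulated from invented constants; scatter was added.)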